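**In the flask.** Alder holds more free base than electrophile, and so does larch. Electrophile, the limiting reagent against nucleophile, gives target and sets acid free; that acid can bind free base or nucleophile, and protic impurity can quench electrophile instead.

in all of them: electrophile 0.10 M
- grey: nucleophile 0.25 M; free base 0.21 M; protic impurity 0.050 M; run made earlier
- blue: nucleophile 0.25 M; free base 0.34 M; protic impurity 0.050 M; run made earlier
- larch: nucleophile 0.250 M; free base 0.450 M; protic impurity 0.0500 M; time 15 min
- alder: nucleophile 0.250 M; free base 0.300 M; protic impurity 0.0500 M; time 15 min

| run | time / min | electrophile / % | target / % |
|---|---|---|---|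
| grey | 0.833 | 88 | 10 |
| grey | 2.00 | 71 | 17 |
| grey | 5.00 | 46 | 38 |
| grey | 10.0 | 22 | 52 |
| blue | 2.50 | 66 | 20 |
| blue | 5.00 | 47 | 39 |
| blue | 8.00 | 29 | 47 |
| blue | 10.0 | 18 | 53 |

(scatter of a reading: 2 percentage points)

- on the list of suspects stand: electrophile + nucleophile -> acid set free + target; nucleophile + acid set free <-> protonated nucleophile; acid set free + free base <-> salt of the base; electrophile + protic impurity -> quenched substrate

- part of the electrophile that has reacted at the end, larch
- part of the electrophile that has reacted at the end, alder
- what raising the concentration of free base from its lowest to its highest value here does to the part of the electrophile that has reacted (changes below 5 percentage points count as none) (no change / it rises / it falls)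

**Base floor.** Each electrophile sets free at most one acid. So if the whole electrophile charge became acid and went onto the base, alder would keep 66.7% of its free base and larch 77.8%. I call this share, charge less electrophile over charge, the base floor.

**Don't touch.** Leave the free base alone, because grey, with less of it than alder, read 46% electrophile at 5.00 min against 47% in blue, inside the scatter of 2 percentage points.

**When you come.** Repeating the fall from 5.00 min to 10.0 min once more gives 89.5% reacted from grey and 93.1% from blue. I commit to the lower figure for both larch and alder at 15 min.

The forecast says 89% for larch, 89% for alder and no change: “the nucleophile stays free and base has no visible effect”.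

**Result.** Larch gives 88.1% and alder 88.1%, no change (0.0051 points), just under my figure.

    electrophile + nucleophile → acid set free + target (k = 0.480 M⁻¹ min⁻¹)
    nucleophile + acid set free ⇌ protonated nucleophile, settled at all times (K = 260 M⁻¹)
    acid set free + free base ⇌ salt of the base, settled at all times (K = 52000 M⁻¹)
    electrophile + protic impurity → quenched substrate (k = 1.40 M⁻¹ min⁻¹)

**Not at rest.** At 15 min alder still holds 12% electrophile. By 150 min that reads 0%, target climbs from 60.4% to 69.4%, and quenched substrate from 27.7% to 30.6%. Alder's free base slips from 79.9% to 77.0%, above its floor of 66.7%. The neighbour of alder with 0.085 M protic impurity has the same floor and stands above it too, at 82.9% free base with 93.0% reacted.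

(All runs were computed from invented constants; the scatter is artificial.)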